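Numbering used: guaiacyl half C7 (ArCH–O), C8 (bridgehead), C9 (OCH2); syringyl half C7', C8', C9'; ring A = O–C7–C8–C8'–C9', ring B = O–C7'–C8'–C8–C9. C9 is a lone methylene between O7' and C8, a formaldehyde carbon, and O7' and O9' are 1,3-related through C8'. The route rests on disconnecting C8–C9 (ring B) together with C7–O9' (ring A): a syn-1-aryl-2-styrylpropane-1,3-diol is tied into its cyclic formal, whose Lewis acid opening gives an O7' oxocarbenium ion; styrene carbon C8 attacks its CH2 and O9' captures the C7 cation, building both rings and two stereocentres in one operation. The erythro side chain is set earlier by an anti-aldol.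

Key step: step 12

Remark: the side-chain carbons are called C7'' (ArCH–OH), C8'' (CH–OAr) and C9'' (CH2OH); the target is read as the erythro (7''S,8''R) ether on a (7S,8R,7'S,8'R) furofuran. TBS = tert-butyldimethylsilyl. Compounds 1, 3, 5, 8, 9 and 11 are taken as commercial. Ylides, enolates and the aryllithium are named in the Why lines only; covalent compounds that persist in the flask are numbered.

Step 1
Reactants: 1 vanillin
Product: 2 4-[(tert-butyldimethylsilyl)oxy]-3-methoxybenzaldehyde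
Conditions: TBSCl, imidazole, DMF, rt
Reagents that add atoms: tert-butyldimethylsilyl chloride, CC(C)(C)[Si](C)(C)Cl
Why: Corey silylation: imidazole-assisted O-silylation of the phenol is fast and chemoselective, the aldehyde is untouched and no stereocentre is formed.

Step 2
Reactants: 2 4-[(tert-butyldimethylsilyl)oxy]-3-methoxybenzaldehyde; 3 (2-carboxyethyl)triphenylphosphonium bromide
Product: 4 (E)-4-{4-[(tert-butyldimethylsilyl)oxy]-3-methoxyphenyl}but-3-enoic acid
Conditions: NaN(SiMe3)2 (2.2 equiv), THF, −78 °C → rt; then aq. HCl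
Reagents that add atoms: none
Why: Wittig olefination with the ylide carboxylate generated from 3 and two equivalents of base should deliver the β,γ-unsaturated acid in one step; such carboxylate ylides give mainly E alkenes with aromatic aldehydes and the double bond stays in styrene conjugation.

Step 3
Reactants: 4 (E)-4-{4-[(tert-butyldimethylsilyl)oxy]-3-methoxyphenyl}but-3-enoic acid; 5 (S)-4-benzyloxazolidin-2-one
Product: 7 (S)-4-benzyl-3-[(E)-4-{4-[(tert-butyldimethylsilyl)oxy]-3-methoxyphenyl}but-3-enoyl]oxazolidin-2-one, via mixed pivalic anhydride 6 (not isolated)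
Conditions: t-BuCOCl, Et3N, THF, −20 °C; then LiCl, 5, −20 °C → rt
Reagents that add atoms: none
Why: N-acylation of the oxazolidinone through the mixed pivalic anhydride under LiCl/Et3N activation is a mild imide synthesis in which the nucleophile attacks the less hindered carbonyl and the styrenyl double bond should not migrate.

Step 4
Reactants: 8 4-bromo-2,6-dimethoxyphenol; 9 bromoacetic acid
Product: 10 2-(4-bromo-2,6-dimethoxyphenoxy)acetic acid
Conditions: NaOH, H2O, 90 °C; then aq. HCl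
Reagents that add atoms: none
Why: Williamson ether synthesis: the phenoxide of 8 displaces bromide from the primary, carboxylate-activated carbon of bromoacetate by SN2 despite the two ortho methoxy groups.

Step 5
Reactants: 10 2-(4-bromo-2,6-dimethoxyphenoxy)acetic acid; 11 (R)-4-benzyloxazolidin-2-one
Product: 13 (R)-4-benzyl-3-[2-(4-bromo-2,6-dimethoxyphenoxy)acetyl]oxazolidin-2-one, via mixed pivalic anhydride 12 (not isolated)
Conditions: t-BuCOCl, Et3N, THF, −20 °C; then LiCl, 11, −20 °C → rt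
Reagents that add atoms: none
Why: The same mixed-anhydride N-acylation as in step 3 attaches the auxiliary that will control both side-chain stereocentres.

Step 6
Reactants: 13 (R)-4-benzyl-3-[2-(4-bromo-2,6-dimethoxyphenoxy)acetyl]oxazolidin-2-one; 2 4-[(tert-butyldimethylsilyl)oxy]-3-methoxybenzaldehyde
Product: 15 (R)-4-benzyl-3-[(2S,3S)-2-(4-bromo-2,6-dimethoxyphenoxy)-3-{4-[(tert-butyldimethylsilyl)oxy]-3-methoxyphenyl}-3-hydroxypropanoyl]oxazolidin-2-one, via trimethylsilyl ether 14 (not isolated)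
Conditions: MgCl2 (0.2 equiv), Et3N, Me3SiCl, EtOAc, rt; then CF3CO2H (cat.), MeOH
Reagents that add atoms: none
Why: Magnesium halide-catalysed direct anti-aldol reaction of an N-acyloxazolidinone with a non-enolisable aromatic aldehyde: the chelated Z magnesium enolate should be attacked on the face opposite the benzyl group through a boat transition state while silylation of the aldolate drives turnover, which sets C8'' (2S) and C7'' (3S) in the anti, erythro relation (7''S,8''R after reduction).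

Step 7
Reactants: 15 anti-aldol adduct
Product: 16 (1S,2R)-2-(4-bromo-2,6-dimethoxyphenoxy)-1-{4-[(tert-butyldimethylsilyl)oxy]-3-methoxyphenyl}propane-1,3-diol
Conditions: LiBH4, MeOH (1 equiv), THF, 0 °C
Reagents that add atoms: none
Why: Reductive cleavage of the imide with LiBH4 (acyl carbon to CH2OH, auxiliary 11 released) should leave both stereocentres, the aryl bromide and the aryl silyl ether untouched at 0 °C.

Step 8
Reactants: 16 erythro diol
Product: 17 tert-butyl{4-[(1S,2R)-2-(4-bromo-2,6-dimethoxyphenoxy)-1,3-bis[(tert-butyldimethylsilyl)oxy]propyl]-2-methoxyphenoxy}dimethylsilane (tris-TBS ether of 16)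
Conditions: TBSOTf, 2,6-lutidine, CH2Cl2, 0 °C
Reagents that add atoms: tert-butyldimethylsilyl triflate, CC(C)(C)[Si](C)(C)OS(=O)(=O)C(F)(F)F
Why: Silylation with a silyl triflate and a hindered pyridine base covers the primary and the hindered benzylic hydroxyl without acid, so that every hydroxyl of the side chain carries the same fluoride-labile group.

Step 9
Reactants: 17 tris-TBS aryl bromide
Product: 18 4-{[(1S,2R)-1,3-bis[(tert-butyldimethylsilyl)oxy]-1-{4-[(tert-butyldimethylsilyl)oxy]-3-methoxyphenyl}propan-2-yl]oxy}-3,5-dimethoxybenzaldehyde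
Conditions: n-BuLi, THF, −78 °C; then Me2NCHO, −78 → 0 °C; H2O
Reagents that add atoms: N,N-dimethylformamide, CN(C)C=O
Why: Bromine–lithium exchange followed by Bouveault formylation with DMF: exchange at −78 °C is faster than attack on the silyl ethers and the aryllithium adds once to DMF, which unmasks the aldehyde carbon C7'.

Step 10
Reactants: 7 (S)-styrylacetyl imide; 18 syringyl aldehyde
Product: 19 (S)-4-benzyl-3-[(2S,3S)-2-[(E)-2-{4-[(tert-butyldimethylsilyl)oxy]-3-methoxyphenyl}ethenyl]-3-hydroxy-3-(3,5-dimethoxy-4-{[(1S,2R)-1,3-bis[(tert-butyldimethylsilyl)oxy]-1-{4-[(tert-butyldimethylsilyl)oxy]-3-methoxyphenyl}propan-2-yl]oxy}phenyl)propanoyl]oxazolidin-2-one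
Conditions: Bu2BOTf, i-Pr2NEt, CH2Cl2, −78 → 0 °C; then pH 7 buffer, MeOH, H2O2, 0 °C
Reagents that add atoms: none
Why: Evans syn-aldol reaction: the Z boron dienolate of 7 should react at its α-carbon through a Zimmerman–Traxler chair on the face opposite the benzyl group of the dipole-minimised auxiliary, which sets C8' (2S) and C7' (3S) syn and keeps the E styrene.

Step 11
Reactants: 19 syn-aldol adduct
Product: 20 (1S,2R)-2-[(E)-2-{4-[(tert-butyldimethylsilyl)oxy]-3-methoxyphenyl}ethenyl]-1-(3,5-dimethoxy-4-{[(1S,2R)-1,3-bis[(tert-butyldimethylsilyl)oxy]-1-{4-[(tert-butyldimethylsilyl)oxy]-3-methoxyphenyl}propan-2-yl]oxy}phenyl)propane-1,3-diol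
Conditions: LiBH4, MeOH (1 equiv), THF, 0 °C
Reagents that add atoms: none
Why: Reductive removal of the auxiliary with LiBH4 turns C9' into CH2OH and should not epimerise C8', since no enolisable carbonyl remains after hydride delivery.

Step 12
Reactants: 20 syn-2-styryl-1,3-diol
Product: 22 (1S,3aR,4S,6aR)-1-{4-[(tert-butyldimethylsilyl)oxy]-3-methoxyphenyl}-4-(3,5-dimethoxy-4-{[(1S,2R)-1,3-bis[(tert-butyldimethylsilyl)oxy]-1-{4-[(tert-butyldimethylsilyl)oxy]-3-methoxyphenyl}propan-2-yl]oxy}phenyl)tetrahydro-1H,3H-furo[3,4-c]furan (tetra-TBS hedyotol C), via cyclic formal 21 (not isolated)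
Conditions: CH2(OMe)2 (1.2 equiv), Me3SiOTf (2.5 equiv), 2,6-di-tert-butyl-4-methylpyridine, CH2Cl2, −78 → −20 °C; then Et3N
Reagents that add atoms: dimethoxymethane, COCOC
Why: Me3SiOTf first joins O7' and O9' of 20 through the CH2 of dimethoxymethane (cyclic formal 21), then silylates the less hindered acetal oxygen O9' and opens the ring to the oxocarbenium ion O7'=C9H2; the E styrene attacks C9 with its β-carbon C8 (C8–C9 bond) and the benzylic cation at C7, stabilised by the para silyloxy group, is captured by O9' with release of the silyl cation. The closest known reaction type is the acetal-initiated Prins bicyclisation, an oxocarbenium–alkene cyclisation ended by a tethered oxygen nucleophile. Ring B closes 5-exo-trig with respect to the styrene (oxocarbenium C=O inside the ring) and ring A closes by 5-exo-trig capture of the quinoid cation. C8 is controlled by the ring fusion, because only the cation with C7 cis to C9' can be trapped while the trans cation should revert by retro-Prins fragmentation, and C7 is controlled by the convex face of the forming bicycle (aryl exo, a net anti addition of C9 and O9' across the E double bond); C7' and C8' come from 20 and place the syringyl group exo. The step needs opening of the formal at O9' and not at O7' (favoured by the less hindered, more basic primary oxygen), attack at C8 and not C7 (favoured by the benzylic cation), and no ionisation of C7'–O (the 4-alkoxy group of the syringyl ring is twisted out of conjugation by its two ortho methoxy groups) or of the silyl ethers (hindered base, low temperature).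

Step 13
Reactants: 22 tetra-TBS hedyotol C
Product: 23 hedyotol C
Conditions: Bu4NF, AcOH, THF, 0 °C → rt
Reagents that add atoms: none
Why: Fluoride-mediated global desilylation cleaves the two aryl and the two alkyl silyl ethers, the acetic acid buffer keeps the phenols protonated so that the para-hydroxybenzylic centres C7 and C7'' are not ionised through quinone methides, and no stereocentre is touched.

Compound list

1 | vanillin (4-hydroxy-3-methoxybenzaldehyde) | COc1cc(C=O)ccc1O | starting material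
2 | 4-[(tert-butyldimethylsilyl)oxy]-3-methoxybenzaldehyde | COc1cc(C=O)ccc1O[Si](C)(C)C(C)(C)C | intermediate
3 | (2-carboxyethyl)triphenylphosphonium bromide | OC(=O)CC[P+](c1ccccc1)(c1ccccc1)c1ccccc1.[Br-] | starting material
4 | (E)-4-{4-[(tert-butyldimethylsilyl)oxy]-3-methoxyphenyl}but-3-enoic acid | COc1cc(/C=C/CC(=O)O)ccc1O[Si](C)(C)C(C)(C)C | intermediate
5 | (S)-4-benzyloxazolidin-2-one | O=C1N[C@@H](Cc2ccccc2)CO1 | starting material
6 | mixed anhydride of acid 4 with pivalic acid | COc1cc(/C=C/CC(=O)OC(=O)C(C)(C)C)ccc1O[Si](C)(C)C(C)(C)C | intermediate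
7 | (S)-4-benzyl-3-[(E)-4-{4-[(tert-butyldimethylsilyl)oxy]-3-methoxyphenyl}but-3-enoyl]oxazolidin-2-one | COc1cc(/C=C/CC(=O)N2[C@@H](Cc3ccccc3)COC2=O)ccc1O[Si](C)(C)C(C)(C)C | intermediate
8 | 4-bromo-2,6-dimethoxyphenol | COc1cc(Br)cc(OC)c1O | starting material
9 | bromoacetic acid | OC(=O)CBr | starting material
10 | 2-(4-bromo-2,6-dimethoxyphenoxy)acetic acid | COc1cc(Br)cc(OC)c1OCC(=O)O | intermediate
11 | (R)-4-benzyloxazolidin-2-one | O=C1N[C@H](Cc2ccccc2)CO1 | starting material
12 | mixed anhydride of acid 10 with pivalic acid | COc1cc(Br)cc(OC)c1OCC(=O)OC(=O)C(C)(C)C | intermediate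
13 | (R)-4-benzyl-3-[2-(4-bromo-2,6-dimethoxyphenoxy)acetyl]oxazolidin-2-one | COc1cc(Br)cc(OC)c1OCC(=O)N1[C@H](Cc2ccccc2)COC1=O | intermediate
14 | O-trimethylsilyl ether of anti-aldol adduct 15 | COc1cc(Br)cc(OC)c1O[C@H](C(=O)N1[C@H](Cc2ccccc2)COC1=O)[C@@H](O[Si](C)(C)C)c1ccc(O[Si](C)(C)C(C)(C)C)c(OC)c1 | intermediate
15 | (R)-4-benzyl-3-[(2S,3S)-2-(4-bromo-2,6-dimethoxyphenoxy)-3-{4-[(tert-butyldimethylsilyl)oxy]-3-methoxyphenyl}-3-hydroxypropanoyl]oxazolidin-2-one | COc1cc(Br)cc(OC)c1O[C@H](C(=O)N1[C@H](Cc2ccccc2)COC1=O)[C@@H](O)c1ccc(O[Si](C)(C)C(C)(C)C)c(OC)c1 | intermediate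
16 | (1S,2R)-2-(4-bromo-2,6-dimethoxyphenoxy)-1-{4-[(tert-butyldimethylsilyl)oxy]-3-methoxyphenyl}propane-1,3-diol | COc1cc(Br)cc(OC)c1O[C@H](CO)[C@@H](O)c1ccc(O[Si](C)(C)C(C)(C)C)c(OC)c1 | intermediate
17 | tris-TBS ether of 16: (1S,2R)-2-(4-bromo-2,6-dimethoxyphenoxy)-1,3-bis[(tert-butyldimethylsilyl)oxy]-1-{4-[(tert-butyldimethylsilyl)oxy]-3-methoxyphenyl}propane | COc1cc(Br)cc(OC)c1O[C@H](CO[Si](C)(C)C(C)(C)C)[C@@H](O[Si](C)(C)C(C)(C)C)c1ccc(O[Si](C)(C)C(C)(C)C)c(OC)c1 | intermediate
18 | 4-{[(1S,2R)-1,3-bis[(tert-butyldimethylsilyl)oxy]-1-{4-[(tert-butyldimethylsilyl)oxy]-3-methoxyphenyl}propan-2-yl]oxy}-3,5-dimethoxybenzaldehyde | COc1cc(C=O)cc(OC)c1O[C@H](CO[Si](C)(C)C(C)(C)C)[C@@H](O[Si](C)(C)C(C)(C)C)c1ccc(O[Si](C)(C)C(C)(C)C)c(OC)c1 | intermediate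
19 | syn-aldol adduct: (S)-4-benzyl-3-[(2S,3S)-3-hydroxy-2-[(E)-styryl]-3-arylpropanoyl]oxazolidin-2-one (styryl = 4-TBSO-3-methoxystyryl; aryl = ring of 18) | O=C(N1[C@@H](Cc2ccccc2)COC1=O)[C@@H](/C=C/c1ccc(O[Si](C)(C)C(C)(C)C)c(OC)c1)[C@H](O)c1cc(OC)c(O[C@H](CO[Si](C)(C)C(C)(C)C)[C@@H](O[Si](C)(C)C(C)(C)C)c2ccc(O[Si](C)(C)C(C)(C)C)c(OC)c2)c(OC)c1 | intermediate
20 | (1S,2R)-1-aryl-2-[(E)-2-{4-[(tert-butyldimethylsilyl)oxy]-3-methoxyphenyl}ethenyl]propane-1,3-diol (aryl = ring of 18) | OC[C@@H](/C=C/c1ccc(O[Si](C)(C)C(C)(C)C)c(OC)c1)[C@H](O)c1cc(OC)c(O[C@H](CO[Si](C)(C)C(C)(C)C)[C@@H](O[Si](C)(C)C(C)(C)C)c2ccc(O[Si](C)(C)C(C)(C)C)c(OC)c2)c(OC)c1 | intermediate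
21 | cyclic formal of 20: (4S,5R)-4-aryl-5-[(E)-2-{4-[(tert-butyldimethylsilyl)oxy]-3-methoxyphenyl}ethenyl]-1,3-dioxane (cis) | C1OC[C@@H](/C=C/c2ccc(O[Si](C)(C)C(C)(C)C)c(OC)c2)[C@H](O1)c1cc(OC)c(O[C@H](CO[Si](C)(C)C(C)(C)C)[C@@H](O[Si](C)(C)C(C)(C)C)c2ccc(O[Si](C)(C)C(C)(C)C)c(OC)c2)c(OC)c1 | intermediate
22 | tetra-TBS hedyotol C: (1S,3aR,4S,6aR)-1-(4-TBSO-3-methoxyphenyl)-4-[3,5-dimethoxy-4-(silylated erythro-glyceryloxy)phenyl]tetrahydro-1H,3H-furo[3,4-c]furan | COc1cc([C@H]2OC[C@H]3[C@@H]2CO[C@@H]3c2cc(OC)c(O[C@H](CO[Si](C)(C)C(C)(C)C)[C@@H](O[Si](C)(C)C(C)(C)C)c3ccc(O[Si](C)(C)C(C)(C)C)c(OC)c3)c(OC)c2)ccc1O[Si](C)(C)C(C)(C)C | intermediate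
23 | hedyotol C | COc1cc([C@H]2OC[C@H]3[C@@H]2CO[C@@H]3c2cc(OC)c(O[C@H](CO)[C@@H](O)c3ccc(O)c(OC)c3)c(OC)c2)ccc1O | target

Total step count: 13 steps.
Longest linear sequence: 10 steps (steps 4 to 13, from 8).

Steps most likely to fail

Step 12. The cyclic formal may open at O7' instead of O9', which puts the oxocarbenium ion on the wrong oxygen and leads to the isomeric 2,4-diaryl bicycle, or the methoxymethyl cation may react with the styrene before the formal has formed. The fallback makes the ionisation unambiguous and sets out from 20. The primary hydroxyl is silylated selectively (TBSCl, imidazole, CH2Cl2, 0 °C) to the primary tert-butyldimethylsilyl ether F1. The remaining benzylic hydroxyl is converted (MeOCH2Cl, i-Pr2NEt, Bu4NI, CH2Cl2) into the methoxymethyl ether F2. Treatment of F2 with catalytic Me3SiOTf and 2,6-di-tert-butyl-4-methylpyridine in CH2Cl2 at −78 °C ionises only the methoxymethyl acetal, so the oxocarbenium ion can sit on O7' alone; the Prins closure is ended by the silyl ether oxygen O9' with loss of the silyl group, and the route is rejoined at 22.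

Step 6. The α-aryloxy oxygen may compete for magnesium, which would erode the anti/syn and facial selectivity, or the aldolate may undergo retro-aldol before it is silylated. The fallback uses the boron syn-aldol and a Mitsunobu inversion and sets out from 10. Acid 10 is coupled with 5 (t-BuCOCl, Et3N, LiCl) to the (S)-4-benzyl-3-[2-(4-bromo-2,6-dimethoxyphenoxy)acetyl]oxazolidin-2-one F3. Its Bu2BOTf/i-Pr2NEt aldol reaction with 2 should give the (2S,3R) syn (threo) aldol adduct F4, and LiBH4 reduction the (1R,2R) threo diol F5. Selective silylation (TBSCl, imidazole) gives the primary tert-butyldimethylsilyl ether F6. Mitsunobu reaction at C7'' (4-nitrobenzoic acid, PPh3, DIAD, THF) should give with inversion the erythro 4-nitrobenzoate F7. Methanolysis (K2CO3, MeOH), which also removes the aryl silyl group, gives the erythro phenol alcohol F8, and silylation with TBSOTf/2,6-lutidine rejoins the route at 17.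

Step 2. The Z alkene may form in significant amount, and the strongly basic ylide may cleave the aryl silyl ether. The fallback builds the double bond by condensation and sets out from 2. Wittig homologation with (methoxymethyl)triphenylphosphonium chloride and KN(SiMe3)2 gives the enol ether 1-(2-methoxyethenyl)-4-[(tert-butyldimethylsilyl)oxy]-3-methoxybenzene F9 (E/Z mixture). Mild acid hydrolysis (aq. HCO2H, THF) gives the arylacetaldehyde 2-{4-[(tert-butyldimethylsilyl)oxy]-3-methoxyphenyl}acetaldehyde F10. Decarboxylative Knoevenagel condensation of F10 with malonic acid (piperidinium acetate, DMSO, 100 °C), which gives (E)-alk-3-enoic acids, rejoins the route at 4.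

Further compounds

F1 | step 12 | primary tert-butyldimethylsilyl ether of diol 20 | CC(C)(C)[Si](C)(C)OC[C@@H](/C=C/c1ccc(O[Si](C)(C)C(C)(C)C)c(OC)c1)[C@H](O)c1cc(OC)c(O[C@H](CO[Si](C)(C)C(C)(C)C)[C@@H](O[Si](C)(C)C(C)(C)C)c2ccc(O[Si](C)(C)C(C)(C)C)c(OC)c2)c(OC)c1
F2 | step 12 | methoxymethyl ether of F1 at the benzylic oxygen O7' | CC(C)(C)[Si](C)(C)OC[C@@H](/C=C/c1ccc(O[Si](C)(C)C(C)(C)C)c(OC)c1)[C@H](OCOC)c1cc(OC)c(O[C@H](CO[Si](C)(C)C(C)(C)C)[C@@H](O[Si](C)(C)C(C)(C)C)c2ccc(O[Si](C)(C)C(C)(C)C)c(OC)c2)c(OC)c1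
F3 | step 6 | (S)-4-benzyl-3-[2-(4-bromo-2,6-dimethoxyphenoxy)acetyl]oxazolidin-2-one | COc1cc(Br)cc(OC)c1OCC(=O)N1[C@@H](Cc2ccccc2)COC1=O
F4 | step 6 | (S)-4-benzyl-3-[(2S,3R)-2-(4-bromo-2,6-dimethoxyphenoxy)-3-{4-[(tert-butyldimethylsilyl)oxy]-3-methoxyphenyl}-3-hydroxypropanoyl]oxazolidin-2-one | COc1cc(Br)cc(OC)c1O[C@H](C(=O)N1[C@@H](Cc2ccccc2)COC1=O)[C@H](O)c1ccc(O[Si](C)(C)C(C)(C)C)c(OC)c1
F5 | step 6 | (1R,2R)-2-(4-bromo-2,6-dimethoxyphenoxy)-1-{4-[(tert-butyldimethylsilyl)oxy]-3-methoxyphenyl}propane-1,3-diol | COc1cc(Br)cc(OC)c1O[C@H](CO)[C@H](O)c1ccc(O[Si](C)(C)C(C)(C)C)c(OC)c1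
F6 | step 6 | (1R,2R)-2-(4-bromo-2,6-dimethoxyphenoxy)-3-[(tert-butyldimethylsilyl)oxy]-1-{4-[(tert-butyldimethylsilyl)oxy]-3-methoxyphenyl}propan-1-ol | COc1cc(Br)cc(OC)c1O[C@H](CO[Si](C)(C)C(C)(C)C)[C@H](O)c1ccc(O[Si](C)(C)C(C)(C)C)c(OC)c1
F7 | step 6 | (1S,2R)-2-(4-bromo-2,6-dimethoxyphenoxy)-3-[(tert-butyldimethylsilyl)oxy]-1-{4-[(tert-butyldimethylsilyl)oxy]-3-methoxyphenyl}propyl 4-nitrobenzoate | COc1cc(Br)cc(OC)c1O[C@H](CO[Si](C)(C)C(C)(C)C)[C@@H](OC(=O)c1ccc(cc1)[N+](=O)[O-])c1ccc(O[Si](C)(C)C(C)(C)C)c(OC)c1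
F8 | step 6 | 4-[(1S,2R)-2-(4-bromo-2,6-dimethoxyphenoxy)-3-[(tert-butyldimethylsilyl)oxy]-1-hydroxypropyl]-2-methoxyphenol | COc1cc(Br)cc(OC)c1O[C@H](CO[Si](C)(C)C(C)(C)C)[C@@H](O)c1ccc(O)c(OC)c1
F9 | step 2 | 1-(2-methoxyethenyl)-4-[(tert-butyldimethylsilyl)oxy]-3-methoxybenzene (E/Z mixture) | COC=Cc1ccc(O[Si](C)(C)C(C)(C)C)c(OC)c1
F10 | step 2 | 2-{4-[(tert-butyldimethylsilyl)oxy]-3-methoxyphenyl}acetaldehyde | O=CCc1ccc(O[Si](C)(C)C(C)(C)C)c(OC)c1
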